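In both dioxanes C2 is the aryl-bearing carbon (on O1), C3 the CH2O-bearing carbon (on O4), and the substituent on the fused benzene ring sits at C7. The retrosynthesis cuts the propenol C=C, then in each dioxane O1–C2 and O4–C3, and the outer C2–C3 bond (made as a Wittig C=C on the formyl group of the inner bicycle).
Enabling feature: in the inner dioxane, C3 is the carbinol carbon of a 3-arylpropane-1,2-diol. C2 is the benzylic carbon of catechol ring C, para to that ring's 4-oxygen, so it can travel as a plain CH2 and become a donor-stabilised cation only when the ring closes.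
Forward order: L-DOPA gives an (S)-arylpropanediol. A Mitsunobu reaction with 3,4-dihydroxybenzaldehyde forms O4–C3, and DDQ closes O1–C2 (inner ring). The formyl group is grown by three carbons, the same Mitsunobu/DDQ pair builds the outer ring, and the side chain comes last.
Stereochemistry: inner C3 is the α-carbon of L-DOPA (retentive diazotisation, one Mitsunobu inversion), and inner C2 is relayed from it in the closure. Outer C3 comes from a Sharpless epoxidation with L-(+)-tartrate (then one Mitsunobu inversion), and outer C2 is relayed likewise. The E-alkene comes from a stabilised ylide.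

Key step: step 8

Remark: with these locants the C7 substituent is meta to O1 and para to O4. MOM = CH2OCH3 and TBS = SiMe2tBu. [inner] = (2S,3S)-2-[3,4-bis(methoxymethoxy)phenyl]-3-[(TBSO)methyl]-2,3-dihydro-1,4-benzodioxin-7-yl. L-DOPA, 3,4-dihydroxybenzaldehyde and methyl (triphenylphosphoranylidene)acetate are taken as commercial.

Step 1
Reactants: 1 L-DOPA
Product: 2 O,O'-diacetyl-L-DOPA hydrochloride
Conditions: AcCl, CF3CO2H, 0 °C to rt; Et2O precipitation
Reagents that add atoms: acetyl chloride, CC(=O)Cl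
Why: Chemoselective O-acylation in strong acid, where the amine is fully protonated and inert, so only the two phenols are acetylated, which masks the catechol against nitrosation and quinone formation in the next step and leaves the α-stereocentre untouched.

Step 2
Reactants: 2 O,O'-diacetyl-L-DOPA hydrochloride
Product: 5 (S)-3-(3,4-diacetoxyphenyl)-2-hydroxypropanoic acid, via diazonium carboxylate 3 (not isolated), via alpha-lactone 4 (not isolated)
Conditions: NaNO2, 0.5 M aq. H2SO4, 0 °C to rt
Reagents that add atoms: water, O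
Why: Diazotisation of an α-amino acid with net retention, because the carboxylate of 3 expels N2 from the rear to give 4 and water opens 4 at the same carbon, so two inversions keep the S configuration, while the acetylated ring is too electron-poor to be nitrosated or to intervene as a phenonium ion.

Step 3
Reactants: 5 (S)-3-(3,4-diacetoxyphenyl)-2-hydroxypropanoic acid
Product: 6 methyl (S)-3-(3,4-dihydroxyphenyl)-2-hydroxypropanoate
Conditions: MeOH, H2SO4 (cat.), reflux
Reagents that add atoms: methanol, CO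
Why: Fischer esterification with concurrent acid-catalysed transesterification of both aryl acetates to methyl acetate, conditions under which an α-hydroxy ester does not racemise.

Step 4
Reactants: 6 methyl (S)-3-(3,4-dihydroxyphenyl)-2-hydroxypropanoate
Product: 7 methyl (S)-3-[3,4-bis(methoxymethoxy)phenyl]-2-hydroxypropanoate
Conditions: MOMCl (2.2 equiv), K2CO3, acetone, 0 °C to rt, inert gas
Reagents that add atoms: chloromethyl methyl ether, COCCl
Why: Williamson-type O-alkylation in which carbonate ionises only the two phenols and not the secondary alcohol, so the catechol is capped selectively with two alkoxy-type donors that the later hydride abstraction needs.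

Step 5
Reactants: 7 methyl (S)-3-[3,4-bis(methoxymethoxy)phenyl]-2-hydroxypropanoate
Product: 8 (S)-3-[3,4-bis(methoxymethoxy)phenyl]propane-1,2-diol
Conditions: LiAlH4, THF, 0 °C
Reagents that add atoms: none
Why: Standard LiAlH4 reduction of an α-hydroxy ester to the 1,2-diol, which touches neither the carbinol stereocentre nor the MOM acetals.

Step 6
Reactants: 8 (S)-3-[3,4-bis(methoxymethoxy)phenyl]propane-1,2-diol
Product: 9 (S)-1-[3,4-bis(methoxymethoxy)phenyl]-3-(TBSO)propan-2-ol
Conditions: TBSCl (1.05 equiv), imidazole, CH2Cl2, 0 °C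
Reagents that add atoms: tert-butyldimethylsilyl chloride, CC(C)(C)[Si](C)(C)Cl
Why: Sterically controlled monosilylation, since one equivalent of bulky TBSCl reacts at the primary hydroxyl of a 1,2-diol well before the secondary one and so leaves the carbinol free for substitution.

Step 7
Reactants: 9 (S)-1-[3,4-bis(methoxymethoxy)phenyl]-3-(TBSO)propan-2-ol; 10 3,4-dihydroxybenzaldehyde (1.5 equiv)
Product: 11 4-{[(R)-1-[3,4-bis(methoxymethoxy)phenyl]-3-(TBSO)propan-2-yl]oxy}-3-hydroxybenzaldehyde
Conditions: PPh3, DIAD, THF, 0 °C to rt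
Reagents that add atoms: none
Why: Mitsunobu etherification in which the 4-OH of 10, para to the formyl group and by far the more acidic phenol, is the one ionised and displaces the activated secondary alcohol by SN2 with inversion (S to R), leaving the 3-OH free for the ring closure.

Step 8
Reactants: 11 4-{[(R)-1-[3,4-bis(methoxymethoxy)phenyl]-3-(TBSO)propan-2-yl]oxy}-3-hydroxybenzaldehyde
Product: 13 (2S,3S)-2-[3,4-bis(methoxymethoxy)phenyl]-3-[(TBSO)methyl]-2,3-dihydro-1,4-benzodioxine-7-carbaldehyde, via benzylic cation 12 (not isolated)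
Conditions: DDQ (1.2 equiv), 4 Å MS, CH2Cl2, 0 °C to rt
Reagents that add atoms: none
Why: DDQ forms a charge-transfer complex with the bis-MOM catechol ring C and takes hydride from its benzylic CH2, which lies para to the 4-OMOM oxygen, giving the quinone-methide-like cation 12 paired with the reduced quinone anion. The 3-OH of the benzaldehyde ring then adds to this sp2 carbon in a 6-exo-trig closure (O1–C2) and gives its proton to the reduced quinone. The closest known reaction type is the DDQ oxidative cyclisation of electron-rich arylalkanes bearing a pendant hydroxyl, as in the conversion of 1-aryl-3-(2-hydroxyphenyl)propanes into flavans and the DDQ C4-etherification of protected flavan-3-ols. C2 is controlled by C3: in the half-chair transition state the CH2OTBS group is pseudo-equatorial and the phenol attacks the face that also places the aryl group pseudo-equatorial, giving the (2S,3S)-trans ring, and any acid-mediated re-ionisation could only drain a cis isomer to this more stable product. The step needs site selectivity between the two arenes, which the formyl group secures by raising the oxidation potential of the phenol-bearing ring, while only ring C carries a benzylic C–H bond. Over-oxidation of 13 should be slow because its remaining benzylic C–H sits next to an aryloxy oxygen whose lone pair is engaged by the formyl-substituted ring, as in p-alkoxybenzyl aryl ethers, which resist DDQ, and the sieves keep water from intercepting 12.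

Step 9
Reactants: 13 inner trans-benzodioxane aldehyde ([inner]-CHO); 14 methyl (triphenylphosphoranylidene)acetate
Product: 15 methyl (E)-3-[inner]prop-2-enoate
Conditions: toluene, 80 °C
Reagents that add atoms: none
Why: Wittig olefination with a stabilised ylide, which converts aromatic aldehydes into E-enoates under neutral conditions and leaves the acetals, the silyl ether and the dioxane stereocentres alone.

Step 10
Reactants: 15 methyl (E)-3-[inner]prop-2-enoate
Product: 16 (E)-3-[inner]prop-2-en-1-ol
Conditions: DIBAL-H (2.5 equiv), CH2Cl2, −78 °C; Rochelle salt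
Reagents that add atoms: none
Why: DIBAL-H 1,2-reduction of an α,β-unsaturated ester at low temperature gives the E-allylic alcohol without conjugate reduction or MOM cleavage.

Step 11
Reactants: 16 (E)-3-[inner]prop-2-en-1-ol
Product: 17 [(2S,3S)-3-[inner]oxiran-2-yl]methanol
Conditions: Ti(OiPr)4 (10 mol %), L-(+)-DIPT (12 mol %), TBHP, 4 Å MS, CH2Cl2, −25 °C; basic work-up, used crude
Reagents that add atoms: tert-butyl hydroperoxide, CC(C)(C)OO
Why: Sharpless asymmetric epoxidation, in which L-(+)-tartrate delivers oxygen to the face of the E-allylic alcohol that gives the (2S,3S)-epoxy alcohol under reagent control (the remote dioxane centres have no say), and the sensitive p-alkoxyaryl epoxide is carried on without chromatography.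

Step 12
Reactants: 17 [(2S,3S)-3-[inner]oxiran-2-yl]methanol
Product: 18 (R)-3-[inner]propane-1,2-diol
Conditions: H2 (1 atm), 10 % Pd/C, EtOAc, rt
Reagents that add atoms: none
Why: Palladium-catalysed benzylic hydrogenolysis cleaves the strained benzylic C–O bond of the aryl epoxide far faster than the unstrained benzylic aryl ether of the dioxane, and the other epoxide C–O bond is not involved, so the carbinol centre is retained and is called R only because the CIP ranking changes.

Step 13
Reactants: 18 (R)-3-[inner]propane-1,2-diol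
Product: 19 (R)-1-[inner]-3-(TBSO)propan-2-ol
Conditions: TBSCl (1.05 equiv), imidazole, CH2Cl2, 0 °C
Reagents that add atoms: tert-butyldimethylsilyl chloride, CC(C)(C)[Si](C)(C)Cl
Why: Sterically controlled monosilylation of the primary hydroxyl of a 1,2-diol, as in step 6.

Step 14
Reactants: 19 (R)-1-[inner]-3-(TBSO)propan-2-ol; 10 3,4-dihydroxybenzaldehyde (1.5 equiv)
Product: 20 4-{[(S)-1-[inner]-3-(TBSO)propan-2-yl]oxy}-3-hydroxybenzaldehyde
Conditions: PPh3, DIAD, THF, 0 °C to rt
Reagents that add atoms: none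
Why: Mitsunobu etherification through the more acidic 4-OH of 10 with SN2 inversion of the carbinol (R to S), which forms the outer O4–C3 bond and leaves the 3-OH free.

Step 15
Reactants: 20 4-{[(S)-1-[inner]-3-(TBSO)propan-2-yl]oxy}-3-hydroxybenzaldehyde
Product: 22 (2R,3R)-2-[inner]-3-[(TBSO)methyl]-2,3-dihydro-1,4-benzodioxine-7-carbaldehyde, via benzylic cation 21 (not isolated)
Conditions: DDQ (1.2 equiv), 4 Å MS, CH2Cl2, 0 °C to rt
Reagents that add atoms: none
Why: Second DDQ benzylic C–H etherification, in which hydride leaves the CH2 para to O4 of the dialkoxy-type ring B, cation 21 is captured 6-exo-trig by the 3-OH of the formyl-deactivated ring A, the pseudo-equatorial CH2OTBS group at C3 steers the aryl group pseudo-equatorial so that C2 becomes R (trans), and the inner C2–H should be spared because it belongs to the less donating bis-MOM ring and is flanked by inductively withdrawing aryloxy-bearing carbons.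

Step 16
Reactants: 22 (2R,3R)-2-[inner]-3-[(TBSO)methyl]-2,3-dihydro-1,4-benzodioxine-7-carbaldehyde; 14 methyl (triphenylphosphoranylidene)acetate
Product: 23 methyl (E)-3-{(2R,3R)-2-[inner]-3-[(TBSO)methyl]-2,3-dihydro-1,4-benzodioxin-7-yl}prop-2-enoate
Conditions: toluene, 80 °C
Reagents that add atoms: none
Why: Wittig olefination with the stabilised ylide sets the E-alkene of the side chain under neutral conditions.

Step 17
Reactants: 23 fully protected enoate
Product: 24 methyl (E)-3-{(2R,3R)-2-[(2S,3S)-2-(3,4-dihydroxyphenyl)-3-(hydroxymethyl)-2,3-dihydro-1,4-benzodioxin-7-yl]-3-(hydroxymethyl)-2,3-dihydro-1,4-benzodioxin-7-yl}prop-2-enoate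
Conditions: HCl (1.25 M in MeOH), 0 to 40 °C
Reagents that add atoms: none
Why: Acid-catalysed methanolysis (acetal exchange and desilylation) removes both aryl MOM ethers and both primary TBS ethers at the enoate stage, where no ionisable cinnamyl alcohol is present, the methyl ester is degenerate towards methanol, and any reversible opening of a benzylic O1–C2 bond recloses to the favoured trans ring.

Step 18
Reactants: 24 tetrahydroxy enoate
Product: 25 target CNP0234042.2
Conditions: DIBAL-H (10 equiv), THF, −78 to 0 °C; Rochelle salt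
Reagents that add atoms: none
Why: DIBAL-H 1,2-reduction of a cinnamate that carries free phenols, the standard entry to monolignol-type cinnamyl alcohols, in which the four hydroxyl groups are only converted into aluminium alkoxides by the excess reagent and released on neutral work-up, so the acid-sensitive product never meets acid.

Compound list
1 | L-DOPA, (S)-2-amino-3-(3,4-dihydroxyphenyl)propanoic acid | N[C@@H](Cc1ccc(O)c(O)c1)C(=O)O | starting material
2 | O,O'-diacetyl-L-DOPA hydrochloride | Cl.N[C@@H](Cc1ccc(OC(C)=O)c(OC(C)=O)c1)C(=O)O | intermediate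
3 | (S)-2-diazonio-3-(3,4-diacetoxyphenyl)propanoate (diazonium carboxylate) | N#[N+][C@@H](Cc1ccc(OC(C)=O)c(OC(C)=O)c1)C(=O)[O-] | intermediate
4 | (R)-3-(3,4-diacetoxybenzyl)oxiran-2-one (alpha-lactone) | O=C1O[C@@H]1Cc2ccc(OC(C)=O)c(OC(C)=O)c2 | intermediate
5 | (S)-3-(3,4-diacetoxyphenyl)-2-hydroxypropanoic acid | O[C@@H](Cc1ccc(OC(C)=O)c(OC(C)=O)c1)C(=O)O | intermediate
6 | methyl (S)-3-(3,4-dihydroxyphenyl)-2-hydroxypropanoate | O[C@@H](Cc1ccc(O)c(O)c1)C(=O)OC | intermediate
7 | methyl (S)-3-[3,4-bis(methoxymethoxy)phenyl]-2-hydroxypropanoate | O[C@@H](Cc1ccc(OCOC)c(OCOC)c1)C(=O)OC | intermediate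
8 | (S)-3-[3,4-bis(methoxymethoxy)phenyl]propane-1,2-diol | O[C@@H](Cc1ccc(OCOC)c(OCOC)c1)CO | intermediate
9 | (S)-1-[3,4-bis(methoxymethoxy)phenyl]-3-(TBSO)propan-2-ol | O[C@@H](Cc1ccc(OCOC)c(OCOC)c1)CO[Si](C)(C)C(C)(C)C | intermediate
10 | 3,4-dihydroxybenzaldehyde | O=Cc1ccc(O)c(O)c1 | starting material
11 | 4-{[(R)-1-[3,4-bis(methoxymethoxy)phenyl]-3-(TBSO)propan-2-yl]oxy}-3-hydroxybenzaldehyde | O=Cc1ccc(O[C@@H](CO[Si](C)(C)C(C)(C)C)Cc2ccc(OCOC)c(OCOC)c2)c(O)c1 | intermediate
12 | benzylic (quinone-methide-like) cation from 11 | O=Cc1ccc(O[C@@H](CO[Si](C)(C)C(C)(C)C)[CH+]c2ccc(OCOC)c(OCOC)c2)c(O)c1 | intermediate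
13 | (2S,3S)-2-[3,4-bis(methoxymethoxy)phenyl]-3-[(TBSO)methyl]-2,3-dihydro-1,4-benzodioxine-7-carbaldehyde | O=Cc1ccc2c(c1)O[C@@H](c1ccc(OCOC)c(OCOC)c1)[C@H](CO[Si](C)(C)C(C)(C)C)O2 | intermediate
14 | methyl (triphenylphosphoranylidene)acetate | COC(=O)C=P(c1ccccc1)(c1ccccc1)c1ccccc1 | starting material
15 | methyl (E)-3-[inner]prop-2-enoate | COC(=O)/C=C/c1ccc2c(c1)O[C@@H](c1ccc(OCOC)c(OCOC)c1)[C@H](CO[Si](C)(C)C(C)(C)C)O2 | intermediate
16 | (E)-3-[inner]prop-2-en-1-ol | OC/C=C/c1ccc2c(c1)O[C@@H](c1ccc(OCOC)c(OCOC)c1)[C@H](CO[Si](C)(C)C(C)(C)C)O2 | intermediate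
17 | [(2S,3S)-3-[inner]oxiran-2-yl]methanol | OC[C@@H]3O[C@H]3c1ccc2c(c1)O[C@@H](c1ccc(OCOC)c(OCOC)c1)[C@H](CO[Si](C)(C)C(C)(C)C)O2 | intermediate
18 | (R)-3-[inner]propane-1,2-diol | O[C@H](Cc1ccc2c(c1)O[C@@H](c1ccc(OCOC)c(OCOC)c1)[C@H](CO[Si](C)(C)C(C)(C)C)O2)CO | intermediate
19 | (R)-1-[inner]-3-(TBSO)propan-2-ol | O[C@H](Cc1ccc2c(c1)O[C@@H](c1ccc(OCOC)c(OCOC)c1)[C@H](CO[Si](C)(C)C(C)(C)C)O2)CO[Si](C)(C)C(C)(C)C | intermediate
20 | 4-{[(S)-1-[inner]-3-(TBSO)propan-2-yl]oxy}-3-hydroxybenzaldehyde | O=Cc1ccc(O[C@H](CO[Si](C)(C)C(C)(C)C)Cc2ccc3c(c2)O[C@@H](c2ccc(OCOC)c(OCOC)c2)[C@H](CO[Si](C)(C)C(C)(C)C)O3)c(O)c1 | intermediate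
21 | benzylic cation from 20 | O=Cc1ccc(O[C@H](CO[Si](C)(C)C(C)(C)C)[CH+]c2ccc3c(c2)O[C@@H](c2ccc(OCOC)c(OCOC)c2)[C@H](CO[Si](C)(C)C(C)(C)C)O3)c(O)c1 | intermediate
22 | (2R,3R)-2-[inner]-3-[(TBSO)methyl]-2,3-dihydro-1,4-benzodioxine-7-carbaldehyde | O=Cc1ccc2c(c1)O[C@H](c1ccc3c(c1)O[C@@H](c1ccc(OCOC)c(OCOC)c1)[C@H](CO[Si](C)(C)C(C)(C)C)O3)[C@@H](CO[Si](C)(C)C(C)(C)C)O2 | intermediate
23 | methyl (E)-3-{(2R,3R)-2-[inner]-3-[(TBSO)methyl]-2,3-dihydro-1,4-benzodioxin-7-yl}prop-2-enoate | COC(=O)/C=C/c1ccc2c(c1)O[C@H](c1ccc3c(c1)O[C@@H](c1ccc(OCOC)c(OCOC)c1)[C@H](CO[Si](C)(C)C(C)(C)C)O3)[C@@H](CO[Si](C)(C)C(C)(C)C)O2 | intermediate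
24 | methyl (E)-3-{(2R,3R)-2-[(2S,3S)-2-(3,4-dihydroxyphenyl)-3-(hydroxymethyl)-2,3-dihydro-1,4-benzodioxin-7-yl]-3-(hydroxymethyl)-2,3-dihydro-1,4-benzodioxin-7-yl}prop-2-enoate | COC(=O)/C=C/c1ccc2c(c1)O[C@H](c1ccc3c(c1)O[C@@H](c1ccc(O)c(O)c1)[C@H](CO)O3)[C@@H](CO)O2 | intermediate
25 | (E)-3-{(2R,3R)-2-[(2S,3S)-2-(3,4-dihydroxyphenyl)-3-(hydroxymethyl)-2,3-dihydro-1,4-benzodioxin-7-yl]-3-(hydroxymethyl)-2,3-dihydro-1,4-benzodioxin-7-yl}prop-2-en-1-ol (CNP0234042.2) | OC/C=C/c1ccc2c(c1)O[C@H](c1ccc3c(c1)O[C@@H](c1ccc(O)c(O)c1)[C@H](CO)O3)[C@@H](CO)O2 | target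

Total step count: 18. Longest linear sequence: 18 steps (1 to 25).

Steps most likely to fail

1. Step 8 (DDQ closure of the inner dioxane).
- What may go wrong: hydride abstraction may be slowed by the inductive pull of the β-aryloxy group. The cation may lose the C3 proton to give an enol ether, may be captured by the reduced quinone, or the product may be oxidised further.
- Fallback, from 11 back to 13: the oxidation mode changes from hydride abstraction to a catechol, o-quinone, quinone methide relay. The two aryl MOM ethers of 11 are removed with TMSOTf/2,2'-bipyridyl and then water, which spares the alkyl TBS ether, to give free catechol ether F1. Ag2O (1 equiv, CH2Cl2, rt) oxidises only the catechol ring to o-quinone F2. A trace of Et3N tautomerises it to the neutral 2-hydroxy-p-quinone methide F3. The neighbouring phenol adds 1,6 to the exocyclic carbon, and rearomatisation gives free-catechol trans-benzodioxane aldehyde F4. MOMCl/K2CO3 in acetone returns to 13.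

2. Step 15 (DDQ closure of the outer dioxane).
- What may go wrong: hydride may be lost instead from the inner C2–H, which is benzylic to ring C and α to oxygen. That would open or dehydrogenate the ring already made.
- Fallback, from 17 back to 22: no C–H oxidation is needed, because the benzylic oxygen that hydrogenolysis would remove serves as the leaving group. Silylation of 17 (TBSCl, imidazole) gives epoxy silyl ether F5. The phenoxide of commercial 4-(benzyloxy)-3-hydroxybenzaldehyde (Cs2CO3, DMF, 60 °C) opens the epoxide at the benzylic carbon with inversion to give (1R,2S)-hydroxy benzylic aryl ether F6. Hydrogenolysis (H2, Pd/C, EtOAc) frees the 4-OH to give phenol F7. An intramolecular Mitsunobu etherification (PPh3, DIAD, THF) then closes O4–C3 with inversion. Two inversions on a trans-epoxide give the trans-(2R,3R) ring, which is 22.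

3. Step 11 (Sharpless epoxidation).
- What may go wrong: the acid-sensitive p-alkoxyaryl epoxide may be opened by isopropoxide, tartrate or adventitious water on titanium, during the reaction or the work-up.
- Fallback, from 15 back to 18: the carbinol is set by enamine catalysis and no epoxide is formed. Hydrogenation of 15 (H2, Pd/C, EtOAc) gives saturated ester F8. DIBAL-H (1 equiv, toluene, −78 °C) gives 3-arylpropanal F9. L-Proline-catalysed α-aminoxylation with nitrosobenzene (MeCN, −20 °C) gives (R)-α-anilinooxy aldehyde F10. This is reduced in the same flask with NaBH4 to (R)-anilinooxy alcohol F11, and H2, Pd/C cleaves the N–O bond to give 18.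

Further compounds
F1 | step 8 | free catechol ether, 4-{[(R)-1-(3,4-dihydroxyphenyl)-3-(TBSO)propan-2-yl]oxy}-3-hydroxybenzaldehyde | O=Cc1ccc(O[C@@H](CO[Si](C)(C)C(C)(C)C)Cc2ccc(O)c(O)c2)c(O)c1
F2 | step 8 | o-quinone of F1 | O=Cc1ccc(O[C@@H](CO[Si](C)(C)C(C)(C)C)CC2=CC(=O)C(=O)C=C2)c(O)c1
F3 | step 8 | 2-hydroxy-p-quinone methide tautomer of F2 | O=Cc1ccc(O[C@@H](CO[Si](C)(C)C(C)(C)C)C=C2C=CC(=O)C(O)=C2)c(O)c1
F4 | step 8 | free-catechol trans-benzodioxane aldehyde, (2S,3S)-2-(3,4-dihydroxyphenyl)-3-[(TBSO)methyl]-2,3-dihydro-1,4-benzodioxine-7-carbaldehyde | O=Cc1ccc2c(c1)O[C@@H](c1ccc(O)c(O)c1)[C@H](CO[Si](C)(C)C(C)(C)C)O2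
F5 | step 15 | epoxy silyl ether, TBS ether of 17 | CC(C)(C)[Si](C)(C)OC[C@@H]3O[C@H]3c1ccc2c(c1)O[C@@H](c1ccc(OCOC)c(OCOC)c1)[C@H](CO[Si](C)(C)C(C)(C)C)O2
F6 | step 15 | (1R,2S)-hydroxy benzylic aryl ether, 4-(benzyloxy)-3-{[(1R,2S)-2-hydroxy-1-[inner]-3-(TBSO)propyl]oxy}benzaldehyde | O=Cc1ccc(OCc2ccccc2)c(O[C@H](c2ccc3c(c2)O[C@@H](c2ccc(OCOC)c(OCOC)c2)[C@H](CO[Si](C)(C)C(C)(C)C)O3)[C@@H](O)CO[Si](C)(C)C(C)(C)C)c1
F7 | step 15 | phenol, 4-hydroxy-3-{[(1R,2S)-2-hydroxy-1-[inner]-3-(TBSO)propyl]oxy}benzaldehyde | O=Cc1ccc(O)c(O[C@H](c2ccc3c(c2)O[C@@H](c2ccc(OCOC)c(OCOC)c2)[C@H](CO[Si](C)(C)C(C)(C)C)O3)[C@@H](O)CO[Si](C)(C)C(C)(C)C)c1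
F8 | step 11 | saturated ester, methyl 3-[inner]propanoate | COC(=O)CCc1ccc2c(c1)O[C@@H](c1ccc(OCOC)c(OCOC)c1)[C@H](CO[Si](C)(C)C(C)(C)C)O2
F9 | step 11 | 3-arylpropanal, 3-[inner]propanal | O=CCCc1ccc2c(c1)O[C@@H](c1ccc(OCOC)c(OCOC)c1)[C@H](CO[Si](C)(C)C(C)(C)C)O2
F10 | step 11 | (R)-α-anilinooxy aldehyde, (R)-2-(anilinooxy)-3-[inner]propanal | c1ccccc1NO[C@H](Cc1ccc2c(c1)O[C@@H](c1ccc(OCOC)c(OCOC)c1)[C@H](CO[Si](C)(C)C(C)(C)C)O2)C=O
F11 | step 11 | (R)-anilinooxy alcohol, (R)-2-(anilinooxy)-3-[inner]propan-1-ol | c1ccccc1NO[C@H](Cc1ccc2c(c1)O[C@@H](c1ccc(OCOC)c(OCOC)c1)[C@H](CO[Si](C)(C)C(C)(C)C)O2)CO
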